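## Retrosynthetic overview

1. Numbering used throughout (germacrane): ten-membered carbocycle C1–C10; lactone O–C12(=O)–C11(=C13H2) fused at C6–C7; C14 = CO2Me on C10; C15 = CH2OH on C4. Enabling feature: the oxygenated ring carbon C8 is bonded to C7, and C7 is allylic to the exocyclic C11=C13 methylene of the lactone ring, so O–C8–C7–C11=C13 is a homoallylic alcohol, the retron of a carbonyl allylation with allylic transposition.
2. Key disconnection C7–C8: the carbocycle is opened to an aldehyde (C8) and a 3-(bromomethyl)butenolide (C13–Br, C7=C11). Both carbons are electrophilic; they are joined after reductive polarity reversal with CrCl2 (intramolecular Nozaki–Hiyama–Kishi allylation). One operation closes the ten-membered ring, sets C7 and C8 and unveils the α-methylene lactone from a monocyclic chain.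
3. C8 ester: the chair transition state should deliver the (8S) carbinol, which is inverted and acylated in one Mitsunobu step with (S)-2-methylbutanoic acid; C15–OH is freed last.
4. Chain assembly: C1=C10 by E-selective Wittig; butenolide by esterification of the C6 allylic alcohol with 2-(bromomethyl)acrylic acid and ring-closing metathesis; C4 and C6 from (R)-5-(trityloxymethyl)butyrolactone by trans-selective allylation.
5. Ring order: lactone ring first (step 13), ten-membered ring second (step 16).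

Key step: step 16

Remark: (R)-5-[(trityloxy)methyl]dihydrofuran-2(3H)-one is taken as a catalogue compound; otherwise one tritylation of commercial (R)-5-(hydroxymethyl)dihydrofuran-2(3H)-one precedes step 1.

## Route

Step 1
Reactants: 1 (R)-5-[(trityloxy)methyl]dihydrofuran-2(3H)-one
Product: 2 (3S,5R)-3-allyl-5-[(trityloxy)methyl]dihydrofuran-2(3H)-one
Conditions: LiN(iPr)2, THF, −78 °C; allyl bromide, −78 → −40 °C
Reagents that add atoms: allyl bromide, C=CCBr
Why: Lithium enolate alkylation of a γ-substituted γ-butyrolactone, in which the bulky trityloxymethyl group on C6 shields one face so that the allyl group (C3–C1) should enter trans and set C4 as S.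

Step 2
Reactants: 2 (3S,5R)-3-allyl-5-[(trityloxy)methyl]dihydrofuran-2(3H)-one
Product: 3 (2R,4S)-4-(hydroxymethyl)-1-(trityloxy)hept-6-en-2-ol
Conditions: LiAlH4, THF, 0 °C
Reagents that add atoms: none
Why: Hydride reduction of the lactone to the 1,4-diol (C15–OH and C6–OH) leaves the alkene, the trityl ether and both stereocentres untouched.

Step 3
Reactants: 3 (2R,4S)-4-(hydroxymethyl)-1-(trityloxy)hept-6-en-2-ol
Product: 4 (2R,4S)-4-[(tert-butyldiphenylsilyloxy)methyl]-1-(trityloxy)hept-6-en-2-ol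
Conditions: TBDPSCl (1.05 equiv), imidazole, CH2Cl2, 0 °C
Reagents that add atoms: tert-butyl(chloro)diphenylsilane, CC(C)(C)[Si](Cl)(c1ccccc1)c1ccccc1
Why: Sterically controlled silylation, in which the bulky silyl chloride should react only at the primary C15 hydroxyl and leave the secondary C6 hydroxyl free.

Step 4
Reactants: 4 (2R,4S)-4-[(tert-butyldiphenylsilyloxy)methyl]-1-(trityloxy)hept-6-en-2-ol
Product: 5 (2R,4S)-4-[(tert-butyldiphenylsilyloxy)methyl]hept-6-ene-1,2-diol
Conditions: p-TsOH·H2O (cat.), MeOH/CH2Cl2, rt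
Reagents that add atoms: none
Why: Acid-catalysed methanolysis of the trityl ether through the trityl cation, under conditions that a primary TBDPS ether should survive.

Step 5
Reactants: 5 (2R,4S)-4-[(tert-butyldiphenylsilyloxy)methyl]hept-6-ene-1,2-diol
Product: 7 tert-butyl{[(S)-2-{[(R)-oxiran-2-yl]methyl}pent-4-en-1-yl]oxy}diphenylsilane, via primary monotosylate 6 (not isolated)
Conditions: NaH (2.5 equiv), THF, 0 °C; 1-(p-tolylsulfonyl)imidazole (1.05 equiv), 0 °C → rt
Reagents that add atoms: none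
Why: One-pot 1,2-diol to epoxide conversion, in which the primary alkoxide is sulfonylated and the secondary alkoxide closes by intramolecular Williamson displacement, so the C6–O bond and its configuration are retained.

Step 6
Reactants: 7 tert-butyl{[(S)-2-{[(R)-oxiran-2-yl]methyl}pent-4-en-1-yl]oxy}diphenylsilane
Product: 9 (S)-4-[(tert-butyldiphenylsilyloxy)methyl]-5-[(R)-oxiran-2-yl]pentan-1-ol, via B-alkyl-9-BBN adduct 8 (not isolated)
Conditions: 9-BBN, THF, 0 °C → rt; then 30% H2O2, aq NaOAc, 0 °C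
Reagents that add atoms: hydrogen peroxide, OO
Why: Anti-Markovnikov hydroboration–oxidation of the terminal alkene gives the C1 alcohol, 9-BBN being selective for monosubstituted alkenes and unreactive toward epoxides at room temperature.

Step 7
Reactants: 9 (S)-4-[(tert-butyldiphenylsilyloxy)methyl]-5-[(R)-oxiran-2-yl]pentan-1-ol
Product: 10 (4S,6R)-4-[(tert-butyldiphenylsilyloxy)methyl]oct-7-ene-1,6-diol
Conditions: Me3S+ I− (5 equiv), n-BuLi (4.9 equiv), THF, −10 °C → rt
Reagents that add atoms: trimethylsulfonium iodide, C[S+](C)C.[I-]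
Why: One-carbon homologation of a terminal epoxide to an allylic alcohol by dimethylsulfonium methylide (attack at the terminal carbon C7, then base-induced loss of dimethyl sulfide), which does not touch the C6 carbinol and therefore keeps its configuration.

Step 8
Reactants: 10 (4S,6R)-4-[(tert-butyldiphenylsilyloxy)methyl]oct-7-ene-1,6-diol
Product: 11 (4S,6R)-4-[(tert-butyldiphenylsilyloxy)methyl]-6-hydroxyoct-7-enal
Conditions: TEMPO (10 mol %), PhI(OAc)2 (1.1 equiv), CH2Cl2, rt
Reagents that add atoms: none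
Why: Oxoammonium-mediated oxidation, which is selective for the primary C1 alcohol over the secondary C6 alcohol on steric grounds.

Step 9
Reactants: 12 (3-bromopropoxy)(tert-butyl)dimethylsilane
Product: 13 [3-(tert-butyldimethylsilyloxy)propyl]triphenylphosphonium bromide
Conditions: PPh3, MeCN, reflux
Reagents that add atoms: triphenylphosphine, c1ccc(cc1)P(c1ccccc1)c1ccccc1
Why: SN2 quaternisation of the phosphine by an unhindered primary bromide.

Step 10
Reactants: 13 [3-(tert-butyldimethylsilyloxy)propyl]triphenylphosphonium bromide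
Product: 16 methyl 4-(tert-butyldimethylsilyloxy)-2-(triphenyl-λ5-phosphanylidene)butanoate, via unstabilised ylide 14 (not isolated), via acylphosphonium chloride 15 (not isolated)
Conditions: NaN(SiMe3)2 (1.0 equiv), THF, 0 °C; ClCO2Me (1.0 equiv), −78 °C; NaN(SiMe3)2 (1.0 equiv), −78 °C → rt
Reagents that add atoms: methyl chloroformate, COC(=O)Cl
Why: Bestmann acylation of a phosphorus ylide with a chloroformate, followed by deprotonation of the acylphosphonium salt to the isolable ester-stabilised ylide that carries C8, C9, C10 and C14.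

Step 11
Reactants: 11 (4S,6R)-4-[(tert-butyldiphenylsilyloxy)methyl]-6-hydroxyoct-7-enal; 16 methyl 4-(tert-butyldimethylsilyloxy)-2-(triphenyl-λ5-phosphanylidene)butanoate
Product: 17 methyl (2E,6S,8R)-2-[2-(tert-butyldimethylsilyloxy)ethyl]-6-[(tert-butyldiphenylsilyloxy)methyl]-8-hydroxydeca-2,9-dienoate
Conditions: toluene, 80 °C
Reagents that add atoms: none
Why: Wittig olefination with an α-substituted ester-stabilised ylide, which should give the trisubstituted enoate with the chain (C2) trans to the ester, that is the (E) C1=C10 geometry of the target.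

Step 12
Reactants: 17 methyl (2E,6S,8R)-2-[2-(tert-butyldimethylsilyloxy)ethyl]-6-[(tert-butyldiphenylsilyloxy)methyl]-8-hydroxydeca-2,9-dienoate; 18 2-(bromomethyl)acrylic acid
Product: 19 methyl (2E,6S,8R)-8-{[2-(bromomethyl)acryloyl]oxy}-2-[2-(tert-butyldimethylsilyloxy)ethyl]-6-[(tert-butyldiphenylsilyloxy)methyl]deca-2,9-dienoate
Conditions: N,N'-diisopropylcarbodiimide, DMAP (5 mol %), CH2Cl2, −20 → 0 °C
Reagents that add atoms: none
Why: Steglich (carbodiimide) esterification of the only free hydroxyl (C6), run cold with little DMAP to limit attack on the allylic bromide; the C6–O bond is not broken.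

Step 13
Reactants: 19 methyl (2E,6S,8R)-8-{[2-(bromomethyl)acryloyl]oxy}-2-[2-(tert-butyldimethylsilyloxy)ethyl]-6-[(tert-butyldiphenylsilyloxy)methyl]deca-2,9-dienoate
Product: 20 methyl (2E,6S)-7-[(R)-4-(bromomethyl)-5-oxo-2,5-dihydrofuran-2-yl]-2-[2-(tert-butyldimethylsilyloxy)ethyl]-6-[(tert-butyldiphenylsilyloxy)methyl]hept-2-enoate
Conditions: second-generation Hoveyda–Grubbs catalyst (5–10 mol %), toluene (5 mM), 80 °C, argon sparge
Reagents that add atoms: none
Why: Ring-closing metathesis of an allyl 2-substituted acrylate to the α-substituted butenolide (five-membered ring, C7=C11), with the trisubstituted C1=C10 enoate inert to the catalyst.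

Step 14
Reactants: 20 methyl (2E,6S)-7-[(R)-4-(bromomethyl)-5-oxo-2,5-dihydrofuran-2-yl]-2-[2-(tert-butyldimethylsilyloxy)ethyl]-6-[(tert-butyldiphenylsilyloxy)methyl]hept-2-enoate
Product: 21 methyl (2E,6S)-7-[(R)-4-(bromomethyl)-5-oxo-2,5-dihydrofuran-2-yl]-6-[(tert-butyldiphenylsilyloxy)methyl]-2-(2-hydroxyethyl)hept-2-enoate
Conditions: camphorsulfonic acid (10 mol %), MeOH/CH2Cl2 (1:1), 0 °C
Reagents that add atoms: none
Why: Acid-catalysed methanolysis cleaves the primary TBS ether much faster than the primary TBDPS ether, and the non-nucleophilic acidic medium spares the allylic bromide.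

Step 15
Reactants: 21 methyl (2E,6S)-7-[(R)-4-(bromomethyl)-5-oxo-2,5-dihydrofuran-2-yl]-6-[(tert-butyldiphenylsilyloxy)methyl]-2-(2-hydroxyethyl)hept-2-enoate
Product: 22 methyl (2E,6S)-7-[(R)-4-(bromomethyl)-5-oxo-2,5-dihydrofuran-2-yl]-6-[(tert-butyldiphenylsilyloxy)methyl]-2-(2-oxoethyl)hept-2-enoate
Conditions: Dess–Martin periodinane, NaHCO3, CH2Cl2, 0 °C; used at once
Reagents that add atoms: none
Why: Dess–Martin oxidation under buffered, amine-free conditions gives the C8 aldehyde without moving the β,γ-double bond into conjugation and without touching the bromide.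

Step 16
Reactants: 22 methyl (2E,6S)-7-[(R)-4-(bromomethyl)-5-oxo-2,5-dihydrofuran-2-yl]-6-[(tert-butyldiphenylsilyloxy)methyl]-2-(2-oxoethyl)hept-2-enoate
Product: 24 methyl (3aR,4S,6E,10S,11aR)-10-[(tert-butyldiphenylsilyloxy)methyl]-4-hydroxy-3-methylidene-2-oxo-2,3,3a,4,5,8,9,10,11,11a-decahydrocyclodeca[b]furan-6-carboxylate, via allylchromium dichloride 23 (not isolated)
Conditions: CrCl2 (8 equiv), THF, rt, syringe-pump addition of 22 over 12 h (final 2 mM); then aq NH4Cl
Reagents that add atoms: none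
Why: Two equivalents of CrCl2 reduce the allylic C–Br bond of 22 to the σ-allyl species 23 of trivalent chromium (Cr on C13), whose γ-carbon C7 adds to the tethered aldehyde carbon C8 through a six-membered chair transition state (Cr–O=C8···C7=C11–C13) with transposition of the double bond to the exocyclic C11=C13 position, so that two carbons that are both electrophilic in 22 are joined after polarity reversal at C7. The closest known reaction type is the intramolecular Nozaki–Hiyama–Kishi (Barbier-type) allylation of aldehydes by 2-(bromomethyl)alk-2-enoates, established for ten-membered germacranolide carbocycles, together with the intermolecular allylation of aldehydes by 5-substituted 3-(bromomethyl)butenolides. The ten-membered ring closes in the 10-exo-trig mode at the aldehyde carbonyl (SE2' at the allyl unit), the lactone ring being already in place. C7 is controlled by C6: the aldehyde should add to the butenolide face opposite the C5 branch, which gives the trans ring fusion and lets the C5–C6–C7–C8 torsion take the large value (about 140°) that a ten-membered ring accepts, whereas cis addition would force a nearly eclipsed ring torsion. C8 is controlled by the chair in which the tether carbon C9 is equatorial on the allylchromium unit whose geometry is locked by the lactone (C6 trans to C13 across C7=C11), which places the C8–O bond anti to C6 and should give the (8S) carbinol (4S in the ring numbering of 24), the epimer that the invertive esterification of step 17 requires. The step needs γ- over α-attack (secured by the cyclic transition state), aldehyde over ester chemoselectivity (inherent to organochromium reagents) and ring closure over oligomerisation (secured by slow addition at high dilution).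

Step 17
Reactants: 24 methyl (3aR,4S,6E,10S,11aR)-10-[(tert-butyldiphenylsilyloxy)methyl]-4-hydroxy-3-methylidene-2-oxo-2,3,3a,4,5,8,9,10,11,11a-decahydrocyclodeca[b]furan-6-carboxylate; 25 (S)-2-methylbutanoic acid
Product: 26 methyl (3aS,4R,6E,10S,11aR)-10-[(tert-butyldiphenylsilyloxy)methyl]-3-methylidene-4-{[(S)-2-methylbutanoyl]oxy}-2-oxo-2,3,3a,4,5,8,9,10,11,11a-decahydrocyclodeca[b]furan-6-carboxylate
Conditions: PPh3, diisopropyl azodicarboxylate, toluene, 0 °C → rt
Reagents that add atoms: none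
Why: Mitsunobu esterification, in which SN2 displacement of the C8 alkoxyphosphonium by the carboxylate should invert C8 to R while the stereocentre of the acid is not involved; the change of the 3a descriptor from R to S is a priority effect only.

Step 18
Reactants: 26 methyl (3aS,4R,6E,10S,11aR)-10-[(tert-butyldiphenylsilyloxy)methyl]-3-methylidene-4-{[(S)-2-methylbutanoyl]oxy}-2-oxo-2,3,3a,4,5,8,9,10,11,11a-decahydrocyclodeca[b]furan-6-carboxylate
Product: 27 methyl (3aS,4R,6E,10S,11aR)-10-(hydroxymethyl)-3-methylidene-4-{[(S)-2-methylbutanoyl]oxy}-2-oxo-2,3,3a,4,5,8,9,10,11,11a-decahydrocyclodeca[b]furan-6-carboxylate (CNP0141952.2)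
Conditions: HF·pyridine, THF, 0 °C → rt
Reagents that add atoms: none
Why: Fluoride cleavage of the TBDPS ether under mildly acidic conditions that should spare the three esters, the enoate and the α-methylene lactone.

## Compound list

1 | (R)-5-[(trityloxy)methyl]dihydrofuran-2(3H)-one | O=C1CC[C@H](COC(c2ccccc2)(c2ccccc2)c2ccccc2)O1 | starting material
2 | (3S,5R)-3-allyl-5-[(trityloxy)methyl]dihydrofuran-2(3H)-one | O=C1[C@@H](CC=C)C[C@H](COC(c2ccccc2)(c2ccccc2)c2ccccc2)O1 | intermediate
3 | (2R,4S)-4-(hydroxymethyl)-1-(trityloxy)hept-6-en-2-ol | OC[C@@H](CC=C)C[C@@H](O)COC(c1ccccc1)(c1ccccc1)c1ccccc1 | intermediate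
4 | (2R,4S)-4-[(tert-butyldiphenylsilyloxy)methyl]-1-(trityloxy)hept-6-en-2-ol | CC(C)(C)[Si](c1ccccc1)(c1ccccc1)OC[C@@H](CC=C)C[C@@H](O)COC(c1ccccc1)(c1ccccc1)c1ccccc1 | intermediate
5 | (2R,4S)-4-[(tert-butyldiphenylsilyloxy)methyl]hept-6-ene-1,2-diol | CC(C)(C)[Si](c1ccccc1)(c1ccccc1)OC[C@@H](CC=C)C[C@@H](O)CO | intermediate
6 | (2R,4S)-4-[(tert-butyldiphenylsilyloxy)methyl]-2-hydroxyhept-6-en-1-yl 4-methylbenzenesulfonate (present as its sodium alkoxide) | CC(C)(C)[Si](c1ccccc1)(c1ccccc1)OC[C@@H](CC=C)C[C@@H](O)COS(=O)(=O)c1ccc(C)cc1 | intermediate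
7 | tert-butyl{[(S)-2-{[(R)-oxiran-2-yl]methyl}pent-4-en-1-yl]oxy}diphenylsilane | CC(C)(C)[Si](c1ccccc1)(c1ccccc1)OC[C@@H](CC=C)C[C@@H]1CO1 | intermediate
8 | B-alkyl-9-borabicyclo[3.3.1]nonane adduct of 7 (boron on the terminal carbon) | CC(C)(C)[Si](c1ccccc1)(c1ccccc1)OC[C@@H](CCCB1C2CCCC1CCC2)C[C@@H]1CO1 | intermediate
9 | (S)-4-[(tert-butyldiphenylsilyloxy)methyl]-5-[(R)-oxiran-2-yl]pentan-1-ol | CC(C)(C)[Si](c1ccccc1)(c1ccccc1)OC[C@@H](CCCO)C[C@@H]1CO1 | intermediate
10 | (4S,6R)-4-[(tert-butyldiphenylsilyloxy)methyl]oct-7-ene-1,6-diol | CC(C)(C)[Si](c1ccccc1)(c1ccccc1)OC[C@@H](CCCO)C[C@@H](O)C=C | intermediate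
11 | (4S,6R)-4-[(tert-butyldiphenylsilyloxy)methyl]-6-hydroxyoct-7-enal | CC(C)(C)[Si](c1ccccc1)(c1ccccc1)OC[C@@H](CCC=O)C[C@@H](O)C=C | intermediate
12 | (3-bromopropoxy)(tert-butyl)dimethylsilane | BrCCCO[Si](C)(C)C(C)(C)C | starting material
13 | [3-(tert-butyldimethylsilyloxy)propyl]triphenylphosphonium bromide | [Br-].CC(C)(C)[Si](C)(C)OCCC[P+](c1ccccc1)(c1ccccc1)c1ccccc1 | intermediate
14 | [3-(tert-butyldimethylsilyloxy)propylidene]triphenylphosphorane | CC(C)(C)[Si](C)(C)OCCC=P(c1ccccc1)(c1ccccc1)c1ccccc1 | intermediate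
15 | [4-(tert-butyldimethylsilyloxy)-1-methoxy-1-oxobutan-2-yl]triphenylphosphonium chloride | [Cl-].COC(=O)C(CCO[Si](C)(C)C(C)(C)C)[P+](c1ccccc1)(c1ccccc1)c1ccccc1 | intermediate
16 | methyl 4-(tert-butyldimethylsilyloxy)-2-(triphenyl-λ5-phosphanylidene)butanoate | COC(=O)C(CCO[Si](C)(C)C(C)(C)C)=P(c1ccccc1)(c1ccccc1)c1ccccc1 | intermediate
17 | methyl (2E,6S,8R)-2-[2-(tert-butyldimethylsilyloxy)ethyl]-6-[(tert-butyldiphenylsilyloxy)methyl]-8-hydroxydeca-2,9-dienoate | CC(C)(C)[Si](c1ccccc1)(c1ccccc1)OC[C@@H](CC/C=C(/C(=O)OC)CCO[Si](C)(C)C(C)(C)C)C[C@@H](O)C=C | intermediate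
18 | 2-(bromomethyl)acrylic acid | OC(=O)C(=C)CBr | starting material
19 | methyl (2E,6S,8R)-8-{[2-(bromomethyl)acryloyl]oxy}-2-[2-(tert-butyldimethylsilyloxy)ethyl]-6-[(tert-butyldiphenylsilyloxy)methyl]deca-2,9-dienoate | CC(C)(C)[Si](c1ccccc1)(c1ccccc1)OC[C@@H](CC/C=C(/C(=O)OC)CCO[Si](C)(C)C(C)(C)C)C[C@@H](OC(=O)C(=C)CBr)C=C | intermediate
20 | methyl (2E,6S)-7-[(R)-4-(bromomethyl)-5-oxo-2,5-dihydrofuran-2-yl]-2-[2-(tert-butyldimethylsilyloxy)ethyl]-6-[(tert-butyldiphenylsilyloxy)methyl]hept-2-enoate | BrCC1=C[C@@H](C[C@@H](CO[Si](c2ccccc2)(c2ccccc2)C(C)(C)C)CC/C=C(/C(=O)OC)CCO[Si](C)(C)C(C)(C)C)OC1=O | intermediate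
21 | methyl (2E,6S)-7-[(R)-4-(bromomethyl)-5-oxo-2,5-dihydrofuran-2-yl]-6-[(tert-butyldiphenylsilyloxy)methyl]-2-(2-hydroxyethyl)hept-2-enoate | BrCC1=C[C@@H](C[C@@H](CO[Si](c2ccccc2)(c2ccccc2)C(C)(C)C)CC/C=C(/C(=O)OC)CCO)OC1=O | intermediate
22 | methyl (2E,6S)-7-[(R)-4-(bromomethyl)-5-oxo-2,5-dihydrofuran-2-yl]-6-[(tert-butyldiphenylsilyloxy)methyl]-2-(2-oxoethyl)hept-2-enoate | BrCC1=C[C@@H](C[C@@H](CO[Si](c2ccccc2)(c2ccccc2)C(C)(C)C)CC/C=C(/C(=O)OC)CC=O)OC1=O | intermediate
23 | σ-allyl dichloride of trivalent chromium derived from 22 (Cr on the former CH2Br carbon) | Cl[Cr](Cl)CC1=C[C@@H](C[C@@H](CO[Si](c2ccccc2)(c2ccccc2)C(C)(C)C)CC/C=C(/C(=O)OC)CC=O)OC1=O | intermediate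
24 | methyl (3aR,4S,6E,10S,11aR)-10-[(tert-butyldiphenylsilyloxy)methyl]-4-hydroxy-3-methylidene-2-oxo-2,3,3a,4,5,8,9,10,11,11a-decahydrocyclodeca[b]furan-6-carboxylate | C=C1C(=O)O[C@@H]2C[C@@H](CO[Si](c3ccccc3)(c3ccccc3)C(C)(C)C)CC/C=C(/C(=O)OC)C[C@H](O)[C@@H]12 | intermediate
25 | (S)-2-methylbutanoic acid | CC[C@H](C)C(=O)O | starting material
26 | methyl (3aS,4R,6E,10S,11aR)-10-[(tert-butyldiphenylsilyloxy)methyl]-3-methylidene-4-{[(S)-2-methylbutanoyl]oxy}-2-oxo-2,3,3a,4,5,8,9,10,11,11a-decahydrocyclodeca[b]furan-6-carboxylate | C=C1C(=O)O[C@@H]2C[C@@H](CO[Si](c3ccccc3)(c3ccccc3)C(C)(C)C)CC/C=C(/C(=O)OC)C[C@@H](OC(=O)[C@@H](C)CC)[C@@H]12 | intermediate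
27 | methyl (3aS,4R,6E,10S,11aR)-10-(hydroxymethyl)-3-methylidene-4-{[(S)-2-methylbutanoyl]oxy}-2-oxo-2,3,3a,4,5,8,9,10,11,11a-decahydrocyclodeca[b]furan-6-carboxylate (CNP0141952.2) | C=C1C(=O)O[C@@H]2C[C@@H](CO)CC/C=C(/C(=O)OC)C[C@@H](OC(=O)[C@@H](C)CC)[C@@H]12 | target

## Step count and risks

Total steps: 18. Longest linear sequence: 16 (steps 1–8 and 11–18; steps 9–10 make the ylide).

Steps most likely to fail:

1. Step 16 (ring closure). Intermolecular coupling and reductive loss of the bromide may compete with cyclisation, and discrimination between the two faces of the aldehyde in the chair may be incomplete. The fallback replaces the reductive coupling by an intramolecular allylboration; it sets out from 20 and returns at 24. Bromide 20 is borylated (B2pin2, CuCl, LiCl, KOAc, DMF, rt) to the pinacol allylboronate F1. The TBS ether is cleaved as in step 14 to the alcohol F2, and Dess–Martin oxidation gives the aldehyde F3. F3 is cyclised at high dilution with Sc(OTf)3 (cat.) in toluene; the closed six-membered B–O transition state of this 2-(alkoxycarbonyl)allylboronate should give, after aqueous work-up, the same anti carbinol 24 without any reducing metal.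

2. Step 17 (invertive esterification). Elimination of the activated C8 oxygen toward a conjugated diene, acylation with retention through an acyloxyphosphonium pathway, or reversible phosphine addition to the methylene lactone may erode the inversion. The fallback is a two-step sulfonate displacement from 24 back to 26. Alcohol 24 is converted with ClCH2SO2Cl and pyridine (CH2Cl2, 0 °C) into the chloromethanesulfonate F4. F4 is displaced with inversion by caesium (S)-2-methylbutanoate (from 25 and Cs2CO3, 18-crown-6, toluene, 60 °C) to give 26.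

3. Step 13 (metathesis). Slow turnover of the electron-poor 1,1-disubstituted alkene, catalyst decomposition, or loss of the allylic bromide at the temperature required may stall the ring closure. The fallback introduces the halide after the metathesis; it sets out from 17 and returns at 20. Alcohol 17 is acylated with acryloyl chloride (iPr2NEt, CH2Cl2, 0 °C) to the acrylate F5. Second-generation Grubbs catalyst (CH2Cl2, 40 °C) closes the unsubstituted butenolide F6. Morita–Baylis–Hillman hydroxymethylation (aq formaldehyde, imidazole, THF/H2O) gives the 3-(hydroxymethyl)butenolide F7, and Appel bromination (CBr4, PPh3, CH2Cl2, 0 °C) returns 20.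

Further compounds

F1 | step 16 | methyl (2E,6S)-2-[2-(tert-butyldimethylsilyloxy)ethyl]-6-[(tert-butyldiphenylsilyloxy)methyl]-7-{(R)-5-oxo-4-[(4,4,5,5-tetramethyl-1,3,2-dioxaborolan-2-yl)methyl]-2,5-dihydrofuran-2-yl}hept-2-enoate | CC1(C)OB(CC2=C[C@@H](C[C@@H](CO[Si](c3ccccc3)(c3ccccc3)C(C)(C)C)CC/C=C(/C(=O)OC)CCO[Si](C)(C)C(C)(C)C)OC2=O)OC1(C)C
F2 | step 16 | methyl (2E,6S)-6-[(tert-butyldiphenylsilyloxy)methyl]-2-(2-hydroxyethyl)-7-{(R)-5-oxo-4-[(4,4,5,5-tetramethyl-1,3,2-dioxaborolan-2-yl)methyl]-2,5-dihydrofuran-2-yl}hept-2-enoate | CC1(C)OB(CC2=C[C@@H](C[C@@H](CO[Si](c3ccccc3)(c3ccccc3)C(C)(C)C)CC/C=C(/C(=O)OC)CCO)OC2=O)OC1(C)C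
F3 | step 16 | methyl (2E,6S)-6-[(tert-butyldiphenylsilyloxy)methyl]-2-(2-oxoethyl)-7-{(R)-5-oxo-4-[(4,4,5,5-tetramethyl-1,3,2-dioxaborolan-2-yl)methyl]-2,5-dihydrofuran-2-yl}hept-2-enoate | CC1(C)OB(CC2=C[C@@H](C[C@@H](CO[Si](c3ccccc3)(c3ccccc3)C(C)(C)C)CC/C=C(/C(=O)OC)CC=O)OC2=O)OC1(C)C
F4 | step 17 | methyl (3aS,4S,6E,10S,11aR)-10-[(tert-butyldiphenylsilyloxy)methyl]-4-{[(chloromethyl)sulfonyl]oxy}-3-methylidene-2-oxo-2,3,3a,4,5,8,9,10,11,11a-decahydrocyclodeca[b]furan-6-carboxylate | C=C1C(=O)O[C@@H]2C[C@@H](CO[Si](c3ccccc3)(c3ccccc3)C(C)(C)C)CC/C=C(/C(=O)OC)C[C@H](OS(=O)(=O)CCl)[C@@H]12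
F5 | step 13 | methyl (2E,6S,8R)-8-(acryloyloxy)-2-[2-(tert-butyldimethylsilyloxy)ethyl]-6-[(tert-butyldiphenylsilyloxy)methyl]deca-2,9-dienoate | CC(C)(C)[Si](c1ccccc1)(c1ccccc1)OC[C@@H](CC/C=C(/C(=O)OC)CCO[Si](C)(C)C(C)(C)C)C[C@@H](OC(=O)C=C)C=C
F6 | step 13 | methyl (2E,6S)-2-[2-(tert-butyldimethylsilyloxy)ethyl]-6-[(tert-butyldiphenylsilyloxy)methyl]-7-[(R)-5-oxo-2,5-dihydrofuran-2-yl]hept-2-enoate | O=C1C=C[C@@H](C[C@@H](CO[Si](c2ccccc2)(c2ccccc2)C(C)(C)C)CC/C=C(/C(=O)OC)CCO[Si](C)(C)C(C)(C)C)O1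
F7 | step 13 | methyl (2E,6S)-2-[2-(tert-butyldimethylsilyloxy)ethyl]-6-[(tert-butyldiphenylsilyloxy)methyl]-7-[(R)-4-(hydroxymethyl)-5-oxo-2,5-dihydrofuran-2-yl]hept-2-enoate | OCC1=C[C@@H](C[C@@H](CO[Si](c2ccccc2)(c2ccccc2)C(C)(C)C)CC/C=C(/C(=O)OC)CCO[Si](C)(C)C(C)(C)C)OC1=O
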